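Take the small charge first: the winter run put 7.6 mM of starting material under 30 mM of reagent and stood at 102% of bis adduct by 5.00 d, so each starting material ends up carrying two reagents, a need of 15.2 mM that lies below the charge. The summer run needed 38.0 mM from its 30 mM and stayed near 62% from 4.00 d on.

| flask | starting material | reagent | remark | time |
|---|---|---|---|---|
| winter | 7.6 mM | 30 mM | run made earlier |  |
| summer | 19 mM | 30 mM | run made earlier |  |
| zeta | 12 mM | 30.0 mM |  | 15 d |
| epsilon | 20 mM | 30.0 mM |  | 15 d |
| delta | 30 mM | 30.0 mM |  | 15 d |

| winter: time / d | winter: bis adduct / % | summer: time / d | summer: bis adduct / % |
|---|---|---|---|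
| 0.625 | 58 | 1.04 | 42 |
| 0.833 | 68 | 2.00 | 53 |
| 1.25 | 83 | 3.00 | 58 |
| 2.00 | 93 | 4.00 | 62 |
| 3.00 | 96 | 5.00 | 61 |
| 5.00 | 102 | 6.00 | 62 |
| 8.00 | 103 | 8.00 | 62 |

(each reading ± 2 percentage points)

- "hardly changes" means that all values lie within two and a half points (for a concentration: within two and a half percent of the largest)

- [bis adduct] at the end for zeta, epsilon, delta, in this order
- how that number moves from the first to the last of them (rises, then falls / falls all the way / falls, then rises / rises all the way / hardly changes)

Now count a flask whose reagent has gone, with reagent as the limiting reagent. Suppose the way to bis adduct runs through a first product holding one starting material and one reagent. Charged reagent is then [first product] + 2[bis adduct], charged starting material is [starting material] + [first product] + [bis adduct], and subtraction gives [bis adduct] − [starting material] = charged reagent − charged starting material. Call that right side the reagent surplus, for epsilon 10.0 mM: at the end, [bis adduct] is the surplus plus the starting material left. Summer has a surplus of 11.0 mM and read 11.8 mM, so, if its reagent has gone, about 0.780 mM of starting material stayed, a figure carrying the scatter of 2 percentage points.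

My reckoning: zeta needs 24.0 mM, under its 30.0 mM, so it ends at 12 mM. Epsilon needs 40.0 mM, over its charge, and its surplus plus summer's leftover gives 10.8 mM. Delta has a surplus of 0 mM, so its [bis adduct] equals its [starting material], and summer doesn't say how large they are. Since 15 d is longer than summer took to level, I take the reagent as gone in epsilon and delta. I expect the row to fall, though for delta that is a guess.

The forecast, “Two independent, equivalent sites fit better.”, gives 12 mM, 11.25 mM and 7.5 mM, shape falls all the way: my zeta, an epsilon above mine, and a number for delta where I give none.

The flasks end at 12.0 mM, 10.5 mM and 4.88 mM, shape falls all the way, with delta below the forecast.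

    starting material + reagent → first product (k = 0.170 M⁻¹ min⁻¹)
    reagent + first product → bis adduct (k = 0.0640 M⁻¹ min⁻¹)
    starting material + bis adduct → side product (k = 0.00260 M⁻¹ min⁻¹)

Side product holds two of starting material and two of reagent, so it cancels in the subtraction just as first product does. Epsilon, with reagent at 0%, stands at 10.5 mM, which to rounding is its surplus of 10.0 mM plus the 0.460 mM of starting material left there. Delta, with a surplus of 0 mM and reagent at 0%, ends with bis adduct at 16.3% of its charge and starting material at 16.3%.

The data come from a simulation from invented constants, noise included.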